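The oxepine ring (O1, C2–C5, C5a, C9a) is contracted to a pyran. Oxepine carbon C4 has as neighbours C3, the carbon with the exocyclic CH2, and the benzylic carbon C5; taking C4 out leaves the C3=C4 alkene of a 3-methyl-2H-chromene. In the forward sense one operation, dibromocarbene addition followed by silver-triggered cyclopropyl-to-allyl cation opening, puts that carbon back, makes both of its ring bonds, enlarges the ring to seven members and converts the methyl into the methylene. The substrate is the TBS-protected (3-methyl-2H-chromen-6-yl)methanol, reached by vinylation, O-methallylation and ring-closing metathesis; debromination, desilylation and stearoylation finish the synthesis.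

Key step: step 6

Remark: the target has no stereocentre, so no stereocontrol is needed. Carbene addition and silver-mediated opening are run as one telescoped operation and counted as one step.

Step 1
Reactants: 1 3-bromo-4-hydroxybenzaldehyde; 2 2-ethenyl-4,4,5,5-tetramethyl-1,3,2-dioxaborolane (vinylboronic acid pinacol ester)
Product: 3 3-ethenyl-4-hydroxybenzaldehyde
Conditions: PdCl2(dppf) (3 mol%), K2CO3 (3 equiv), 1,4-dioxane/H2O 4:1, 80 °C, BHT (trace); aq. NH4Cl work-up
Reagents that add atoms: 2-ethenyl-4,4,5,5-tetramethyl-1,3,2-dioxaborolane, C=CB1OC(C)(C)C(C)(C)O1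
Why: Suzuki–Miyaura coupling of an aryl bromide activated by the para formyl group tolerates the free phenol, and coupling before O-alkylation means that zerovalent palladium never meets an o-bromoaryl methallyl ether, which would cyclise by 5-exo carbopalladation instead of coupling.

Step 2
Reactants: 3 3-ethenyl-4-hydroxybenzaldehyde; 4 3-chloro-2-methylprop-1-ene (methallyl chloride)
Product: 5 3-ethenyl-4-[(2-methylprop-2-en-1-yl)oxy]benzaldehyde
Conditions: K2CO3 (2 equiv), DMF, 60 °C
Reagents that add atoms: 3-chloro-2-methylprop-1-ene, C=C(C)CCl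
Why: Williamson ether synthesis, in which the phenol, acidified by the para formyl group, is deprotonated by K2CO3 and its phenoxide displaces the allylic chloride (SN2) far below the temperature of a Claisen rearrangement.

Step 3
Reactants: 5 3-ethenyl-4-[(2-methylprop-2-en-1-yl)oxy]benzaldehyde
Product: 6 {3-ethenyl-4-[(2-methylprop-2-en-1-yl)oxy]phenyl}methanol
Conditions: NaBH4, MeOH, 0 °C
Reagents that add atoms: none
Why: Hydride reduction of the aldehyde with NaBH4 is chemoselective and leaves both alkenes and the allyl aryl ether untouched.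

Step 4
Reactants: 6 {3-ethenyl-4-[(2-methylprop-2-en-1-yl)oxy]phenyl}methanol; 7 tert-butylchlorodimethylsilane (TBSCl)
Product: 8 tert-butyl({3-ethenyl-4-[(2-methylprop-2-en-1-yl)oxy]phenyl}methoxy)dimethylsilane
Conditions: TBSCl, imidazole, CH2Cl2, 0 °C → rt
Reagents that add atoms: tert-butylchlorodimethylsilane, CC(C)(C)[Si](C)(C)Cl
Why: Imidazole-promoted silylation of a primary benzylic alcohol is routine, and the TBS ether is chosen because it withstands KOtBu, the silver salt and t-BuLi and is later removed by fluoride without acid.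

Step 5
Reactants: 8 tert-butyl({3-ethenyl-4-[(2-methylprop-2-en-1-yl)oxy]phenyl}methoxy)dimethylsilane
Product: 9 tert-butyldimethyl[(3-methyl-2H-chromen-6-yl)methoxy]silane
Conditions: second-generation Grubbs catalyst RuCl2(H2IMes)(PCy3)(=CHPh) (3 mol%), CH2Cl2 (0.01 M), 40 °C
Reagents that add atoms: none
Why: Ring-closing metathesis between the styrene and the 1,1-disubstituted methallyl alkene closes the six-membered pyran as a trisubstituted alkene with loss of ethylene, a closure well within reach of the N-heterocyclic-carbene ruthenium catalyst.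

Step 6
Reactants: 9 tert-butyldimethyl[(3-methyl-2H-chromen-6-yl)methoxy]silane; 10 bromoform
Product: 13 tert-butyl[(4-bromo-3-methylidene-2,3-dihydro-1-benzoxepin-7-yl)methoxy]dimethylsilane, via dibromocyclopropane adduct 11 (not isolated), via 2-bromoallyl cation tetrafluoroborate 12 (not isolated)
Conditions: (i) CHBr3 (2.5 equiv), KOtBu (3 equiv), pentane, −20 → 0 °C; filter through Celite, concentrate cold; (ii) AgBF4 (1.5 equiv), 2,6-lutidine (3 equiv), CH2Cl2, −20 °C → rt, dark
Reagents that add atoms: bromoform, BrC(Br)Br
Why: Dibromocarbene, released from bromoform by α-elimination with KOtBu, adds in a concerted [2+1] cycloaddition to the electron-rich, styrene-type C3=C4 bond of 9 (chromene numbering) and gives the necessarily cis-fused dibromocyclopropane 11, whose two ring-fusion stereocentres are transient and are erased in the next event. AgBF4 then abstracts the endo bromide (the one lying over the pyran ring) while the ring-fusion bond breaks in a disrotatory two-electron electrocyclic opening, the cyclopropyl-to-allyl cation rearrangement in which the groups cis to the leaving halide turn inward, so the cis-configured 2-bromoallyl cation 12 is formed inside the enlarged ring. The seven-membered ring is thus closed by one-carbon ring enlargement and not by a cyclisation: the carbene carbon becomes C4 (oxepine numbering), its two bonds to C3 and C5 are the new skeletal bonds, the old C3–C5 bond is the one that breaks, and 13 contains no stereocentre. Cation 12 is stabilised at tertiary C3 and at benzylic C5 by the ortho ring oxygen, and 2,6-lutidine takes a proton from the C3 methyl, which leaves the exocyclic methylene and keeps C4=C5 conjugated with the arene. The closest known reactions are the dihalocarbene–silver ring expansions of cycloalkenes and of 2H-chromenes to 2-halo-1,3-dienes of the next larger ring. The selectivity required is proton loss from the methyl and not from C2 (which would lead to the fully unsaturated 1-benzoxepine); it rests on the hindered base meeting three exposed methyl hydrogens, on the C2–H bonds being poorer hyperconjugative donors because C2 carries oxygen, and on buffered, kinetic conditions that prevent later acid-induced isomerisation.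

Step 7
Reactants: 13 tert-butyl[(4-bromo-3-methylidene-2,3-dihydro-1-benzoxepin-7-yl)methoxy]dimethylsilane
Product: 15 tert-butyldimethyl[(3-methylidene-2,3-dihydro-1-benzoxepin-7-yl)methoxy]silane, via 4-lithio diene 14 (not isolated)
Conditions: t-BuLi (2.1 equiv), THF, −78 °C; then MeOH, −78 °C → rt
Reagents that add atoms: none
Why: Bromine–lithium exchange at the alkenyl bromide with two equivalents of t-BuLi (the second destroys the tert-butyl bromide formed) should be faster at −78 °C than any attack on the allylic aryl ether or the silyl ether, and protonation of the configurationally fixed dienyllithium by methanol gives the C4–H diene without moving the double bonds.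

Step 8
Reactants: 15 tert-butyldimethyl[(3-methylidene-2,3-dihydro-1-benzoxepin-7-yl)methoxy]silane
Product: 16 (3-methylidene-2,3-dihydro-1-benzoxepin-7-yl)methanol
Conditions: TBAF (1.2 equiv), THF, 0 °C → rt
Reagents that add atoms: none
Why: Fluoride-mediated cleavage of the silyl ether is driven by the strong Si–F bond and runs under mildly basic conditions that spare the acid-sensitive exocyclic diene and the 4-alkoxybenzyl alcohol.

Step 9
Reactants: 16 (3-methylidene-2,3-dihydro-1-benzoxepin-7-yl)methanol; 17 octadecanoyl chloride (stearoyl chloride)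
Product: 18 (3-methylidene-2,3-dihydro-1-benzoxepin-7-yl)methyl octadecanoate
Conditions: stearoyl chloride (1.2 equiv), Et3N (2 equiv), DMAP (5 mol%), CH2Cl2, 0 °C → rt
Reagents that add atoms: octadecanoyl chloride, CCCCCCCCCCCCCCCCCC(=O)Cl
Why: DMAP-catalysed acylation of the primary alcohol by the acid chloride (nucleophilic catalysis through the acylpyridinium ion) is reliable, and triethylamine takes up the HCl so that neither the benzylic ester nor the diene meets acid.

Compound list

1 | 3-bromo-4-hydroxybenzaldehyde | O=Cc1ccc(O)c(Br)c1 | starting material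
2 | 2-ethenyl-4,4,5,5-tetramethyl-1,3,2-dioxaborolane (vinylboronic acid pinacol ester) | C=CB1OC(C)(C)C(C)(C)O1 | starting material
3 | 3-ethenyl-4-hydroxybenzaldehyde | O=Cc1ccc(O)c(C=C)c1 | intermediate
4 | 3-chloro-2-methylprop-1-ene (methallyl chloride) | C=C(C)CCl | starting material
5 | 3-ethenyl-4-[(2-methylprop-2-en-1-yl)oxy]benzaldehyde | O=Cc1ccc(OCC(C)=C)c(C=C)c1 | intermediate
6 | {3-ethenyl-4-[(2-methylprop-2-en-1-yl)oxy]phenyl}methanol | OCc1ccc(OCC(C)=C)c(C=C)c1 | intermediate
7 | tert-butylchlorodimethylsilane (TBSCl) | CC(C)(C)[Si](C)(C)Cl | starting material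
8 | tert-butyl({3-ethenyl-4-[(2-methylprop-2-en-1-yl)oxy]phenyl}methoxy)dimethylsilane | C=C(C)COc1ccc(CO[Si](C)(C)C(C)(C)C)cc1C=C | intermediate
9 | tert-butyldimethyl[(3-methyl-2H-chromen-6-yl)methoxy]silane | CC1=Cc2cc(CO[Si](C)(C)C(C)(C)C)ccc2OC1 | intermediate
10 | bromoform (tribromomethane) | BrC(Br)Br | starting material
11 | tert-butyl[(1,1-dibromo-1a-methyl-1,1a,2,7b-tetrahydrocyclopropa[c]chromen-6-yl)methoxy]dimethylsilane (racemic; the cis ring fusion is the only one possible; not isolated) | CC12COc3ccc(CO[Si](C)(C)C(C)(C)C)cc3C1C2(Br)Br | intermediate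
12 | 4-bromo-7-{[(tert-butyldimethylsilyl)oxy]methyl}-3-methyl-2H-1-benzoxepinylium tetrafluoroborate (2-bromoallyl cation, charge shared by C3 and C5; not isolated) | C[C+]1COc2ccc(CO[Si](C)(C)C(C)(C)C)cc2C=C1Br.F[B-](F)(F)F | intermediate
13 | tert-butyl[(4-bromo-3-methylidene-2,3-dihydro-1-benzoxepin-7-yl)methoxy]dimethylsilane | C=C1C(Br)=Cc2cc(CO[Si](C)(C)C(C)(C)C)ccc2OC1 | intermediate
14 | [7-({[tert-butyl(dimethyl)silyl]oxy}methyl)-3-methylidene-2,3-dihydro-1-benzoxepin-4-yl]lithium (not isolated) | [Li]C1=Cc2cc(CO[Si](C)(C)C(C)(C)C)ccc2OCC1=C | intermediate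
15 | tert-butyldimethyl[(3-methylidene-2,3-dihydro-1-benzoxepin-7-yl)methoxy]silane | C=C1C=Cc2cc(CO[Si](C)(C)C(C)(C)C)ccc2OC1 | intermediate
16 | (3-methylidene-2,3-dihydro-1-benzoxepin-7-yl)methanol | C=C1C=Cc2cc(CO)ccc2OC1 | intermediate
17 | octadecanoyl chloride (stearoyl chloride) | CCCCCCCCCCCCCCCCCC(=O)Cl | starting material
18 | (3-methylidene-2,3-dihydro-1-benzoxepin-7-yl)methyl octadecanoate (CNP0302126.0) | C=C1C=Cc2cc(COC(=O)CCCCCCCCCCCCCCCCC)ccc2OC1 | target

Total step count: 9. Longest linear sequence: 9 steps (1 → 18).

Steps most likely to fail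

Step 6. The allyl cation may lose a proton from C2 instead of from the methyl, which would give the ring-conjugated 1-benzoxepine. It may also be intercepted by lutidine, fluoride or traces of water before any proton is lost. The fallback replaces deprotonation by a silicon-directed termination, the known desilylative opening of (2,2-dihalocyclopropyl)methylsilanes to 2-halo-1,3-dienes. It sets out from phenol 3, which is O-alkylated with 2-(chloromethyl)allyl-trimethylsilane (C=C(CCl)C[Si](C)(C)C; K2CO3, DMF, 60 °C) to 3-ethenyl-4-({2-[(trimethylsilyl)methyl]prop-2-en-1-yl}oxy)benzaldehyde F1. NaBH4 in MeOH should then give [3-ethenyl-4-({2-[(trimethylsilyl)methyl]prop-2-en-1-yl}oxy)phenyl]methanol F2, and TBSCl with imidazole its silyl ether tert-butyl{[3-ethenyl-4-({2-[(trimethylsilyl)methyl]prop-2-en-1-yl}oxy)phenyl]methoxy}dimethylsilane F3. Ring-closing metathesis with the second-generation Grubbs catalyst RuCl2(H2IMes)(PCy3)(=CHPh) closes tert-butyldimethyl({3-[(trimethylsilyl)methyl]-2H-chromen-6-yl}methoxy)silane F4. CHBr3 and KOtBu add the carbene to give tert-butyl({1,1-dibromo-1a-[(trimethylsilyl)methyl]-1,1a,2,7b-tetrahydrocyclopropa[c]chromen-6-yl}methoxy)dimethylsilane F5. AgBF4 with 2,6-lutidine in CH2Cl2 opens it to the silyl-substituted 2-bromoallyl cation tetrafluoroborate F6, which is β to silicon and collapses only by loss of the trimethylsilyl group. The position of silicon therefore fixes the exocyclic methylene, and the route is rejoined at bromodiene 13.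

Step 7. t-BuLi may attack the exocyclic methylene in an SN2′ sense with expulsion of the phenoxide, or add to the styrene-type diene, before or after the exchange. The fallback changes the mechanism from halogen–metal exchange to palladium-catalysed hydride transfer and sets out from 13. With Pd(OAc)2, PPh3, HCO2H and Et3N in DMF at 60 °C, zerovalent palladium inserts into the C4–Br bond, formate replaces bromide and loses CO2, and reductive elimination of the alkenyl palladium hydride delivers the C4–H diene. The route is rejoined at 15, and the fallback makes no new compound (F0).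

Step 1. Oxidative addition to the electron-rich o-bromophenoxide may be slow, and the 2-vinylphenol may oligomerise during the hot basic coupling or on work-up. The fallback avoids palladium and builds the vinyl group by formylation and Wittig methylenation. It sets out from 1, which is O-alkylated with 4 (K2CO3, DMF) to 3-bromo-4-[(2-methylprop-2-en-1-yl)oxy]benzaldehyde F7. NaBH4 gives {3-bromo-4-[(2-methylprop-2-en-1-yl)oxy]phenyl}methanol F8, and TBSCl with imidazole gives ({3-bromo-4-[(2-methylprop-2-en-1-yl)oxy]phenyl}methoxy)(tert-butyl)dimethylsilane F9. Bromine–lithium exchange with n-BuLi in THF at −78 °C forms [5-({[tert-butyl(dimethyl)silyl]oxy}methyl)-2-[(2-methylprop-2-en-1-yl)oxy]phenyl]lithium F10, which is trapped cold with DMF, before anionic cyclisation onto the methallyl group can occur, to give 5-({[tert-butyl(dimethyl)silyl]oxy}methyl)-2-[(2-methylprop-2-en-1-yl)oxy]benzaldehyde F11. Wittig methylenation (Ph3PCH3Br, KOtBu, THF, 0 °C) then gives the styrene, and the route is rejoined at 8.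

Further compounds

F1 | step 6 | 3-ethenyl-4-({2-[(trimethylsilyl)methyl]prop-2-en-1-yl}oxy)benzaldehyde | O=Cc1ccc(OCC(=C)C[Si](C)(C)C)c(C=C)c1
F2 | step 6 | [3-ethenyl-4-({2-[(trimethylsilyl)methyl]prop-2-en-1-yl}oxy)phenyl]methanol | OCc1ccc(OCC(=C)C[Si](C)(C)C)c(C=C)c1
F3 | step 6 | tert-butyl{[3-ethenyl-4-({2-[(trimethylsilyl)methyl]prop-2-en-1-yl}oxy)phenyl]methoxy}dimethylsilane | C=C(C[Si](C)(C)C)COc1ccc(CO[Si](C)(C)C(C)(C)C)cc1C=C
F4 | step 6 | tert-butyldimethyl({3-[(trimethylsilyl)methyl]-2H-chromen-6-yl}methoxy)silane | C[Si](C)(C)CC1=Cc2cc(CO[Si](C)(C)C(C)(C)C)ccc2OC1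
F5 | step 6 | tert-butyl({1,1-dibromo-1a-[(trimethylsilyl)methyl]-1,1a,2,7b-tetrahydrocyclopropa[c]chromen-6-yl}methoxy)dimethylsilane (racemic, cis-fused) | C[Si](C)(C)CC12COc3ccc(CO[Si](C)(C)C(C)(C)C)cc3C1C2(Br)Br
F6 | step 6 | 4-bromo-7-{[(tert-butyldimethylsilyl)oxy]methyl}-3-[(trimethylsilyl)methyl]-2H-1-benzoxepinylium tetrafluoroborate (not isolated) | C[Si](C)(C)C[C+]1COc2ccc(CO[Si](C)(C)C(C)(C)C)cc2C=C1Br.F[B-](F)(F)F
F0 | step 7 | none | none
F7 | step 1 | 3-bromo-4-[(2-methylprop-2-en-1-yl)oxy]benzaldehyde | O=Cc1ccc(OCC(C)=C)c(Br)c1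
F8 | step 1 | {3-bromo-4-[(2-methylprop-2-en-1-yl)oxy]phenyl}methanol | OCc1ccc(OCC(C)=C)c(Br)c1
F9 | step 1 | ({3-bromo-4-[(2-methylprop-2-en-1-yl)oxy]phenyl}methoxy)(tert-butyl)dimethylsilane | C=C(C)COc1ccc(CO[Si](C)(C)C(C)(C)C)cc1Br
F10 | step 1 | [5-({[tert-butyl(dimethyl)silyl]oxy}methyl)-2-[(2-methylprop-2-en-1-yl)oxy]phenyl]lithium (not isolated) | [Li]c1cc(CO[Si](C)(C)C(C)(C)C)ccc1OCC(C)=C
F11 | step 1 | 5-({[tert-butyl(dimethyl)silyl]oxy}methyl)-2-[(2-methylprop-2-en-1-yl)oxy]benzaldehyde | C=C(C)COc1ccc(CO[Si](C)(C)C(C)(C)C)cc1C=O
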